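Numbering: flavone O1, C2, C3, C4; ring A = C4a–C8a; ring B = C1'–C6'; ring C = pyranone; ring D = dimethylpyran on C3'/C4'. Cuts in retrosynthetic order: O1–C2, then C4–C4a, then ring D (C3'–CH= and O–CMe2), then C2–C3.
Enabling feature: O2'–C2'–C1'–C2=C3–C4 is a six-atom chain, so O2' can be acylated by C4 to give the α-pyrone ring of a coumarin, a ring that is absent from the target.
This temporary lactone hides the 2'-OH among four phenols and is formed with the prenyl group already on C3. It also fixes the ring-B bonds so that ring D closes at the crowded C3' (coumarin C8) rather than C5', and it stores C4 as an acyl donor.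
Forward order: ring B (bought) → lactone ring (Dieckmann) → ring D (propargyl Claisen/oxa-6π) → lactone opened by a ring-A aryllithium (C4–C4a made, 2'-OH released) → ring C closed by O1 on C2.
Ring A enters as a threefold-symmetric phloroglucinol unit, so neither the union nor the O1 closure has a regiochemical alternative.
Stereochemistry: the target has no stereocentre and no stereogenic double bond, so nothing has to be set.

Key step: step 8

Remark: Kuwanon B as drawn is achiral, so the given SMILES defines a single compound and no enantioselective step is needed.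

Step 1
Reactants: 1 methyl 2,4-dihydroxybenzoate; 2 3-chloro-3-methylbut-1-yne
Product: 3 methyl 2-hydroxy-4-[(2-methylbut-3-yn-2-yl)oxy]benzoate
Conditions: K2CO3, KI (cat.), CuI (cat.), acetone, reflux
Reagents that add atoms: none
Why: Williamson-type O-alkylation with a tertiary propargylic chloride takes place at the free 4-OH, because the 2-OH is held in a hydrogen bond to the ester carbonyl and is the weaker nucleophile.

Step 2
Reactants: 3 methyl 2-hydroxy-4-[(2-methylbut-3-yn-2-yl)oxy]benzoate; 4 5-methylhex-4-enoic acid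
Product: 5 methyl 2-[(5-methylhex-4-enoyl)oxy]-4-[(2-methylbut-3-yn-2-yl)oxy]benzoate
Conditions: DCC, DMAP (cat.), CH2Cl2, 0 °C to rt
Reagents that add atoms: none
Why: Steglich esterification acylates the remaining chelated phenol under neutral conditions that leave the alkyne, the tertiary ether and the trisubstituted alkene untouched.

Step 3
Reactants: 5 methyl 2-[(5-methylhex-4-enoyl)oxy]-4-[(2-methylbut-3-yn-2-yl)oxy]benzoate
Product: 6 4-hydroxy-3-(3-methylbut-2-en-1-yl)-7-[(2-methylbut-3-yn-2-yl)oxy]-2H-chromen-2-one
Conditions: LiHMDS (3 equiv), THF, −78 to 0 °C; cold 1 M HCl quench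
Reagents that add atoms: none
Why: In this Dieckmann-type intramolecular Claisen condensation (the classical 4-hydroxycoumarin synthesis from O-acylsalicylates) the aryl-ester enolate attacks the neighbouring methyl ester 6-exo-trig, and deprotonation of the acidic product drives the reaction, so C2–C3 forms with the prenyl chain already on C3.

Step 4
Reactants: 6 4-hydroxy-3-(3-methylbut-2-en-1-yl)-7-[(2-methylbut-3-yn-2-yl)oxy]-2H-chromen-2-one
Product: 7 4-methoxy-3-(3-methylbut-2-en-1-yl)-7-[(2-methylbut-3-yn-2-yl)oxy]-2H-chromen-2-one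
Conditions: Me2SO4, K2CO3, acetone, reflux
Reagents that add atoms: dimethyl sulfate, COS(=O)(=O)OC
Why: O-methylation of the ambident 4-hydroxycoumarin anion with a hard electrophile gives the 4-methoxycoumarin, which removes the acidic proton, keeps the enol from adding to the prenyl group on heating and installs the leaving group for the last step.

Step 5
Reactants: 7 4-methoxy-3-(3-methylbut-2-en-1-yl)-7-[(2-methylbut-3-yn-2-yl)oxy]-2H-chromen-2-one
Product: 9 4-methoxy-8,8-dimethyl-3-(3-methylbut-2-en-1-yl)-2H,8H-pyrano[2,3-f]chromen-2-one, via allenylphenol 8 (not isolated)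
Conditions: N,N-diethylaniline, 190 °C, Ar
Reagents that add atoms: none
Why: Aromatic propargyl Claisen rearrangement, enolisation to 8, 1,5-hydrogen shift and oxa-6π electrocyclisation build ring D, and the naphthalene-like bond fixation of the coumarin (high C7–C8 bond order) sends the [3,3] shift to C8, as is known for 7-(1,1-dimethylpropargyloxy)coumarins.

Step 6
Reactants: 10 phloroglucinol
Product: 11 1,3,5-tris(prop-2-en-1-yloxy)benzene
Conditions: allyl bromide (3.5 equiv), K2CO3, DMF, 60 °C
Reagents that add atoms: allyl bromide, C=CCBr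
Why: Threefold Williamson etherification in a polar aprotic solvent favours O- over C-allylation and supplies ethers that survive organolithium chemistry and leave later under basic palladium catalysis.

Step 7
Reactants: 11 1,3,5-tris(prop-2-en-1-yloxy)benzene
Product: 12 2-bromo-1,3,5-tris(prop-2-en-1-yloxy)benzene
Conditions: NBS (1.0 equiv), CH2Cl2, −10 °C, dark
Reagents that add atoms: N-bromosuccinimide, O=C1CCC(=O)N1Br
Why: Electrophilic aromatic bromination of a trialkoxybenzene is far faster than attack on the terminal alkenes, all three ring positions are equivalent, and one equivalent of NBS at low temperature should stop at the monobromide.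

Step 8
Reactants: 12 2-bromo-1,3,5-tris(prop-2-en-1-yloxy)benzene; 9 4-methoxy-8,8-dimethyl-3-(3-methylbut-2-en-1-yl)-2H,8H-pyrano[2,3-f]chromen-2-one
Product: 15 (2E)-2-[(5-hydroxy-2,2-dimethyl-2H-chromen-6-yl)(methoxy)methylidene]-5-methyl-1-[2,4,6-tris(prop-2-en-1-yloxy)phenyl]hex-4-en-1-one, via aryllithium 13 (not isolated), via lithium lactolate 14 (not isolated)
Conditions: n-BuLi (1.05 equiv), THF, −78 °C, 15 min; then 9 (0.9 equiv) in THF, −78 to −20 °C; sat. aq NH4Cl; filtration through Et3N-deactivated silica
Reagents that add atoms: none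
Why: Bromine–lithium exchange gives aryllithium 13, which adds 1,2 to the lactone carbonyl of 9 (the future flavone C4); lactolate 14 collapses on warming because it expels the 2'-phenoxide and leaves a vinylogous ester, so one operation makes the C4–C4a bond, cleaves the temporary α-pyrone ring and sets the 2'-OH free. The closest known reaction type is the addition of aryllithium and aryl Grignard reagents to coumarins (the route to 2-aryl-2H-chromen-2-ols and flavylium salts) and, more generally, ketone synthesis by opening of aryl-ester lactones. The step closes no ring and makes no stereocentre; the E geometry of the enol-ether double bond is inherited from the ring and is of no consequence, because C2 becomes sp3 during the next closure. Attack must be 1,2 rather than 1,4, which is secured by the fully substituted, methoxy-deactivated coumarin C4 with its peri hydrogen and prenyl neighbour. Addition must stop after one equivalent, which is secured by the phenoxide-bearing push–pull enone that forms and by its two ortho allyloxy groups, and it must outrun deprotonation of the C3–CH2, which is favoured at −78 °C. The threefold symmetry of the ring-A nucleophile removes every regiochemical question.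

Step 9
Reactants: 15 (2E)-2-[(5-hydroxy-2,2-dimethyl-2H-chromen-6-yl)(methoxy)methylidene]-5-methyl-1-[2,4,6-tris(prop-2-en-1-yloxy)phenyl]hex-4-en-1-one
Product: 17 Kuwanon B, 5,7-dihydroxy-2-(5-hydroxy-2,2-dimethyl-2H-chromen-6-yl)-3-(3-methylbut-2-en-1-yl)-4H-chromen-4-one, via trihydroxy enone 16 (not isolated)
Conditions: Pd(PPh3)4 (5 mol%), K2CO3, degassed MeOH/THF 1:1, rt to 50 °C; aq NaH2PO4 to pH 6
Reagents that add atoms: none
Why: Tsuji–Trost-type deallylation of the aryl allyl ethers (π-allylpalladium captured by methanol) frees the three ring-A phenols without touching the C-bound prenyl group or ring D, and an ortho phenoxide of 16 then closes ring C by 6-endo-trig oxa-Michael addition to C2 and E1cB loss of methoxide, the only irreversible exit in base because the competing 2'-O lactol cannot dehydrate without acid.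

Compound list
1 | methyl 2,4-dihydroxybenzoate | COC(=O)c1ccc(O)cc1O | starting material
2 | 3-chloro-3-methylbut-1-yne | C#CC(C)(C)Cl | starting material
3 | methyl 2-hydroxy-4-[(2-methylbut-3-yn-2-yl)oxy]benzoate | COC(=O)c1ccc(OC(C)(C)C#C)cc1O | intermediate
4 | 5-methylhex-4-enoic acid | CC(C)=CCCC(=O)O | starting material
5 | methyl 2-[(5-methylhex-4-enoyl)oxy]-4-[(2-methylbut-3-yn-2-yl)oxy]benzoate | COC(=O)c1ccc(OC(C)(C)C#C)cc1OC(=O)CCC=C(C)C | intermediate
6 | 4-hydroxy-3-(3-methylbut-2-en-1-yl)-7-[(2-methylbut-3-yn-2-yl)oxy]-2H-chromen-2-one | CC(C)=CCc1c(O)c2ccc(OC(C)(C)C#C)cc2oc1=O | intermediate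
7 | 4-methoxy-3-(3-methylbut-2-en-1-yl)-7-[(2-methylbut-3-yn-2-yl)oxy]-2H-chromen-2-one | CC(C)=CCc1c(OC)c2ccc(OC(C)(C)C#C)cc2oc1=O | intermediate
8 | 7-hydroxy-4-methoxy-8-(3-methylbuta-1,2-dien-1-yl)-3-(3-methylbut-2-en-1-yl)-2H-chromen-2-one (allenylphenol) | CC(C)=CCc1c(OC)c2ccc(O)c(C=C=C(C)C)c2oc1=O | intermediate
9 | 4-methoxy-8,8-dimethyl-3-(3-methylbut-2-en-1-yl)-2H,8H-pyrano[2,3-f]chromen-2-one | CC(C)=CCc1c(OC)c2ccc3c(c2oc1=O)C=CC(C)(C)O3 | intermediate
10 | phloroglucinol | Oc1cc(O)cc(O)c1 | starting material
11 | 1,3,5-tris(prop-2-en-1-yloxy)benzene | C=CCOc1cc(OCC=C)cc(OCC=C)c1 | intermediate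
12 | 2-bromo-1,3,5-tris(prop-2-en-1-yloxy)benzene | C=CCOc1cc(OCC=C)c(Br)c(OCC=C)c1 | intermediate
13 | [2,4,6-tris(prop-2-en-1-yloxy)phenyl]lithium (aryllithium) | [Li]c1c(OCC=C)cc(OCC=C)cc1OCC=C | intermediate
14 | lithium 4-methoxy-8,8-dimethyl-3-(3-methylbut-2-en-1-yl)-2-[2,4,6-tris(prop-2-en-1-yloxy)phenyl]-2H,8H-pyrano[2,3-f]chromen-2-olate (lithium lactolate, racemic) | [Li]OC1(c2c(OCC=C)cc(OCC=C)cc2OCC=C)Oc2c(ccc3c2C=CC(C)(C)O3)C(OC)=C1CC=C(C)C | intermediate
15 | (2E)-2-[(5-hydroxy-2,2-dimethyl-2H-chromen-6-yl)(methoxy)methylidene]-5-methyl-1-[2,4,6-tris(prop-2-en-1-yloxy)phenyl]hex-4-en-1-one (acyl group cis to the chromenyl group) | O=C(c1c(OCC=C)cc(OCC=C)cc1OCC=C)/C(CC=C(C)C)=C(OC)\c1ccc2c(c1O)C=CC(C)(C)O2 | intermediate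
16 | (2E)-2-[(5-hydroxy-2,2-dimethyl-2H-chromen-6-yl)(methoxy)methylidene]-5-methyl-1-(2,4,6-trihydroxyphenyl)hex-4-en-1-one (trihydroxy enone) | O=C(c1c(O)cc(O)cc1O)/C(CC=C(C)C)=C(OC)\c1ccc2c(c1O)C=CC(C)(C)O2 | intermediate
17 | Kuwanon B (achiral) | CC(C)=CCc1c(-c2ccc3c(c2O)C=CC(C)(C)O3)oc2cc(O)cc(O)c2c1=O | target

Total step count: 9. Longest linear sequence: 7 (steps 1, 2, 3, 4, 5, 8, 9).

Steps most likely to fail

Step 8. The aryllithium may abstract a proton from the doubly allylic CH2 on C3. It may also attack coumarin C4 with loss of methoxide, or fail to add because both partners are hindered. The fallback sets out from 9 and comes back at 15, and it replaces acyl substitution by addition to an aldehyde followed by oxidation. DIBAL-H (toluene, −78 °C) should reduce the lactone to the racemic lactol 4-methoxy-8,8-dimethyl-3-(3-methylbut-2-en-1-yl)-2H,8H-pyrano[2,3-f]chromen-2-ol F1. Two equivalents of aryllithium 13 (the first deprotonates the lactol) should add to its open hydroxy-enal form. This gives the racemic allylic alcohol 6-{(1E)-3-hydroxy-1-methoxy-2-(3-methylbut-2-en-1-yl)-3-[2,4,6-tris(prop-2-en-1-yloxy)phenyl]prop-1-en-1-yl}-2,2-dimethyl-2H-chromen-5-ol F2. Activated MnO2 in CH2Cl2 should then oxidise this benzylic, allylic alcohol to 15.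

Step 9. The π-allylpalladium species may C-allylate the liberated electron-rich ring A. Ring closure may also be slow, because the 2'-phenoxide feeds electron density into C2. The fallback sets out from 9 and 10 and comes back at 17, and it changes the closure from base-driven to acid-catalysed with no π-allyl species present. Phloroglucinol 10 is converted (NaH, MOMCl, DMF) into 1,3,5-tris(methoxymethoxy)benzene F3. F3 is lithiated between two MOM ethers by directed ortho-metalation (n-BuLi, THF, 0 °C) and added to 9 as in step 8. The released 2'-phenoxide is capped in the flask with MOMCl to give the tetra-MOM enone (2E)-2-{methoxy[5-(methoxymethoxy)-2,2-dimethyl-2H-chromen-6-yl]methylidene}-5-methyl-1-[2,4,6-tris(methoxymethoxy)phenyl]hex-4-en-1-one F4. Dilute HCl in MeOH at 40 °C should cleave the acetals, the two ketone-flanking ones first. A freed ring-A hydroxyl should close onto C2 with loss of methanol before the 2'-OH is unmasked, giving 17.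

Step 3. The aryl-ester enolate may fragment to a ketene and a phenoxide, or methoxide may cleave the acyl group, faster than the ring closes. The fallback sets out from 3 and 4 and comes back at 6, and it replaces the intramolecular condensation by a crossed Claisen condensation followed by lactonisation. Acid 4 is esterified (EtI, K2CO3, DMF) to ethyl 5-methylhex-4-enoate F5. Its lithium enolate (LDA, THF, −78 °C, 3.5 equiv) should condense with the methyl ester of the lithium salt of 3. The product is the racemic β-keto ester ethyl 2-{2-hydroxy-4-[(2-methylbut-3-yn-2-yl)oxy]benzoyl}-5-methylhex-4-enoate F6. F6 should lactonise through its free phenol with loss of ethanol (K2CO3 cat., MeCN, 40 °C) to 6, and its stereocentre disappears on enolisation.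

Further compounds
F1 | step 8 | 4-methoxy-8,8-dimethyl-3-(3-methylbut-2-en-1-yl)-2H,8H-pyrano[2,3-f]chromen-2-ol (racemic lactol) | CC(C)=CCC1=C(OC)c2ccc3c(c2OC1O)C=CC(C)(C)O3
F2 | step 8 | 6-{(1E)-3-hydroxy-1-methoxy-2-(3-methylbut-2-en-1-yl)-3-[2,4,6-tris(prop-2-en-1-yloxy)phenyl]prop-1-en-1-yl}-2,2-dimethyl-2H-chromen-5-ol (racemic) | OC(c1c(OCC=C)cc(OCC=C)cc1OCC=C)/C(CC=C(C)C)=C(OC)\c1ccc2c(c1O)C=CC(C)(C)O2
F3 | step 9 | 1,3,5-tris(methoxymethoxy)benzene | COCOc1cc(OCOC)cc(OCOC)c1
F4 | step 9 | (2E)-2-{methoxy[5-(methoxymethoxy)-2,2-dimethyl-2H-chromen-6-yl]methylidene}-5-methyl-1-[2,4,6-tris(methoxymethoxy)phenyl]hex-4-en-1-one | O=C(c1c(OCOC)cc(OCOC)cc1OCOC)/C(CC=C(C)C)=C(OC)\c1ccc2c(c1OCOC)C=CC(C)(C)O2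
F5 | step 3 | ethyl 5-methylhex-4-enoate | CCOC(=O)CCC=C(C)C
F6 | step 3 | ethyl 2-{2-hydroxy-4-[(2-methylbut-3-yn-2-yl)oxy]benzoyl}-5-methylhex-4-enoate (racemic) | CCOC(=O)C(CC=C(C)C)C(=O)c1ccc(OC(C)(C)C#C)cc1O
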